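**Retrosynthetic overview**

1. Rings A, B and C are bought intact as racemic naringenin (1); O7-methylation gives racemic sakuranetin (2), so no ring is built from scratch.
2. Key disconnection, C3–OH (carbon–oxygen): 2 is hydroxylated at C3 in a stereoconvergent step. Ring C opens at C2–O1 to the chalcone (3) and re-closes until the catalyst-bound (2S)-enolate (4) is oxygenated, giving (2R,3R)-7-O-methylaromadendrin (5) with both ring C stereocentres.
3. Last disconnection, C6–C(benzylic): 5 and 1-(4-hydroxyphenyl)ethanol (6) are joined through the para-quinone methide (7) under a chiral phosphoric acid to give the target (8) with the (R) benzylic centre.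
4. Ring order: ring C is the only ring that is re-formed (reversibly, in step 2); rings A and B are never touched.

Assumption: commercial naringenin is used as the racemate (its C2 configuration is erased in step 2); the ligand and acid enantiomers that give the configurations shown are chosen from the sense seen in the first run, both mirror images of each being commercial.

**Route**

Step 1
Reactants: 1 naringenin (racemic 5,7-dihydroxy-2-(4-hydroxyphenyl)chroman-4-one)
Product: 2 sakuranetin (racemic 5-hydroxy-2-(4-hydroxyphenyl)-7-methoxychroman-4-one)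
Conditions: Me2SO4 (1.05 equiv), K2CO3 (1.1 equiv), acetone, 25→40 °C
Reagents that add atoms: dimethyl sulfate, COS(=O)(=O)OC
Why: Williamson-type O-methylation under acidity control: the 7-OH (para to the carbonyl) is the most acidic phenol, the 5-OH is chelated to C4=O and the 4'-OH is less acidic, so one equivalent of base and dimethyl sulfate methylates O7 selectively, and no stereocentre is set.

Step 2
Reactants: 2 sakuranetin (racemic)
Product: 5 (2R,3R)-7-O-methylaromadendrin, via ring-opened chalcone 3 (not isolated), via zinc-bound (2S)-enolate 4 (not isolated)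
Conditions: Zn(OAc)2 (10 mol%), DBFOX/Ph [4,6-dibenzofurandiyl-2,2'-bis(4-phenyloxazoline)] (11 mol%, of the appropriate hand for (2R,3R)-5), Bu4NOAc (30 mol%), sulfonyloxaziridine (1.1 equiv, syringe pump, 12 h), 4 Å MS, CH2Cl2/THF 4:1, 30 °C
Reagents that add atoms: (±)-trans-3-phenyl-2-(phenylsulfonyl)oxaziridine (Davis oxaziridine), O=S(=O)(c1ccccc1)N1OC1c1ccccc1
Why: Proposed new method: dynamic kinetic asymmetric α-hydroxylation of a racemic flavanone, in which the 5-O/4-C=O pair of 2 chelates the chiral zinc bis(oxazoline) Lewis acid, acetate generates the zinc-bound enolate, and the sulfonyloxaziridine transfers oxygen to C3 only where the enolate face left open by the ligand is also the face anti to the C2 aryl group (enolate 4, giving the 2,3-trans product and setting C3 by catalyst control), whereas the mismatched (2R)-enolate instead expels the O1 phenoxide (E1cB retro-oxa-Michael) to achiral chalcone 3, which re-closes and thereby feeds both enantiomers of 2 into (2R,3R)-5 (C2 set by the dynamic resolution); the closest known reaction types are the chiral-Lewis-acid-catalysed α-hydroxylation of β-keto esters and oxindoles with sulfonyloxaziridines and the base-mediated racemisation of flavanones through their chalcones.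

Step 3
Reactants: 5 (2R,3R)-7-O-methylaromadendrin; 6 1-(4-hydroxyphenyl)ethanol (racemic)
Product: 8 (2R,3R)-3,5-dihydroxy-2-(4-hydroxyphenyl)-6-[(1R)-1-(4-hydroxyphenyl)ethyl]-7-methoxychroman-4-one (target), via para-quinone methide 7 (not isolated)
Conditions: TRIP [3,3'-bis(2,4,6-triisopropylphenyl)-1,1'-binaphthyl-2,2'-diyl hydrogen phosphate] (10 mol%, enantiomer chosen for the required benzylic configuration), 5 Å MS, CHCl3/EtOAc 9:1, 35 °C, 6 (1.5 equiv) added over 8 h
Reagents that add atoms: none
Why: Chiral-phosphoric-acid-catalysed Friedel–Crafts 1,6-addition to an in situ para-quinone methide: the acid dehydrates 6 to 7 and holds it by hydrogen bonding while its P=O accepts the 5-OH hydrogen bond, so the only ring A carbon ortho to a free hydroxyl (C6) attacks one face of 7 inside the chiral ion pair and sets the (R) benzylic centre under catalyst control, the remote C2 and C3 centres exerting little bias.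

**Compound list**

1 | naringenin, racemic 5,7-dihydroxy-2-(4-hydroxyphenyl)chroman-4-one | O=C1CC(c2ccc(O)cc2)Oc2cc(O)cc(O)c12 | starting material
2 | sakuranetin, racemic 5-hydroxy-2-(4-hydroxyphenyl)-7-methoxychroman-4-one | COc1cc(O)c2c(c1)OC(c1ccc(O)cc1)CC2=O | intermediate
3 | ring-opened chalcone, (E)-1-(2,6-dihydroxy-4-methoxyphenyl)-3-(4-hydroxyphenyl)prop-2-en-1-one | COc1cc(O)c(C(=O)/C=C/c2ccc(O)cc2)c(O)c1 | intermediate (not isolated)
4 | zinc-bound (2S)-enolate of sakuranetin, drawn as the free enol (2S)-2-(4-hydroxyphenyl)-7-methoxy-2H-chromene-4,5-diol | COc1cc(O)c2c(c1)O[C@H](c1ccc(O)cc1)C=C2O | intermediate (not isolated)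
5 | (2R,3R)-7-O-methylaromadendrin, (2R,3R)-3,5-dihydroxy-2-(4-hydroxyphenyl)-7-methoxychroman-4-one | COc1cc2c(c(O)c1)C(=O)[C@H](O)[C@@H](c1ccc(O)cc1)O2 | intermediate
6 | 1-(4-hydroxyphenyl)ethanol (racemic) | CC(O)c1ccc(O)cc1 | starting material
7 | para-quinone methide, 4-ethylidenecyclohexa-2,5-dien-1-one | CC=C1C=CC(=O)C=C1 | intermediate (not isolated)
8 | (2R,3R)-3,5-dihydroxy-2-(4-hydroxyphenyl)-6-[(1R)-1-(4-hydroxyphenyl)ethyl]-7-methoxychroman-4-one | COc1cc2c(c(O)c1[C@H](C)c1ccc(O)cc1)C(=O)[C@H](O)[C@@H](c1ccc(O)cc1)O2 | target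

**Step count and risks**

Total steps: 3. Longest linear sequence: 3 (1 → 2 → 5 → 8).

Steps most likely to fail:

1. **Step 2 (the proposed new step).** Risks:
   - Acetate-mediated enolisation of the chelated ketone may be too slow.
   - Over-oxidation of 5 may give the flavonol.
   - Ligand discrimination between the two enolates may be modest. A single epimerisation of 5 gives only a separable cis diastereomer, never the enantiomer.

   Fallback with known chemistry, setting out from 2 and coming back at 5: treatment of 2 with excess NaH and MOMCl in DMF opens ring C by retro-oxa-Michael and caps all three phenoxides. This gives (E)-1-[4-methoxy-2,6-bis(methoxymethoxy)phenyl]-3-[4-(methoxymethoxy)phenyl]prop-2-en-1-one F4. Juliá–Colonna epoxidation (poly-L-leucine, urea–H2O2, DBU, THF) gives the (αR,βS)-epoxy ketone [(2R,3S)-3-[4-(methoxymethoxy)phenyl]oxiran-2-yl][4-methoxy-2,6-bis(methoxymethoxy)phenyl]methanone F5. HCl in MeOH at 45 °C removes the three MOM groups, and either of the two equivalent freed ortho-phenols opens the epoxide at the benzylic carbon (6-endo, inversion) to return (2R,3R)-5.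

2. **Step 3.** Risks:
   - Alkylation at C8 instead of C6, because the 5-OH is chelated and may direct only weakly.
   - Incomplete control of the benzylic centre.
   - Self-condensation of 6 and 7.

   Because 5 is a single enantiomer, every isomeric by-product is a diastereomer or regioisomer and can be removed on achiral phases.

   Fallback, setting out from 5 and coming back at 8: iodination with BnMe3N·ICl2 and CaCO3 in CH2Cl2/MeOH, directed ortho to the free 5-OH, gives (2R,3R)-3,5-dihydroxy-2-(4-hydroxyphenyl)-6-iodo-7-methoxychroman-4-one F6. Separately, 4-ethynylphenol is converted by α-selective protoboration (CuCl, SIMes·HCl, NaOtBu, B2pin2, MeOH) into 4-[1-(4,4,5,5-tetramethyl-1,3,2-dioxaborolan-2-yl)ethenyl]phenol F7. Suzuki–Miyaura coupling of the two (Pd(PPh3)4, K3PO4, degassed dioxane/H2O, 50 °C) gives (2R,3R)-3,5-dihydroxy-2-(4-hydroxyphenyl)-6-[1-(4-hydroxyphenyl)ethenyl]-7-methoxychroman-4-one F8. Chiral-phosphoric-acid-catalysed transfer hydrogenation with a Hantzsch ester, through the quinone methide of this hydroxyaryl-substituted 1,1-diarylethene, then sets the (R) benzylic centre and delivers 8.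

3. **Step 1.** Risk: competing methylation at O4' (7,4'-dimethyl ether) or incomplete conversion, giving mixtures that are tedious to separate.

   Fallback, setting out from 1 and coming back at 2: Ac2O in pyridine gives naringenin 5,7,4'-triacetate F1. Thiophenol and imidazole in NMP remove only the 7-O-acetyl group to give 5,4'-di-O-acetylnaringenin F2. Mitsunobu methylation (MeOH, PPh3, DIAD) gives 5,4'-di-O-acetylsakuranetin F3. K2CO3 in MeOH cleaves both acetates to give 2.

**Further compounds**

F1 | step 1 | naringenin 5,7,4'-triacetate (racemic) | CC(=O)Oc1ccc(cc1)C1CC(=O)c2c(OC(C)=O)cc(OC(C)=O)cc2O1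
F2 | step 1 | 5,4'-di-O-acetylnaringenin (racemic, 7-OH free) | CC(=O)Oc1ccc(cc1)C1CC(=O)c2c(OC(C)=O)cc(O)cc2O1
F3 | step 1 | 5,4'-di-O-acetylsakuranetin (racemic) | CC(=O)Oc1ccc(cc1)C1CC(=O)c2c(OC(C)=O)cc(OC)cc2O1
F4 | step 2 | (E)-1-[4-methoxy-2,6-bis(methoxymethoxy)phenyl]-3-[4-(methoxymethoxy)phenyl]prop-2-en-1-one | COCOc1ccc(/C=C/C(=O)c2c(OCOC)cc(OC)cc2OCOC)cc1
F5 | step 2 | [(2R,3S)-3-[4-(methoxymethoxy)phenyl]oxiran-2-yl][4-methoxy-2,6-bis(methoxymethoxy)phenyl]methanone | O=C(c1c(OCOC)cc(OC)cc1OCOC)[C@@H]1O[C@H]1c1ccc(OCOC)cc1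
F6 | step 3 | (2R,3R)-3,5-dihydroxy-2-(4-hydroxyphenyl)-6-iodo-7-methoxychroman-4-one | COc1cc2c(c(O)c1I)C(=O)[C@H](O)[C@@H](c1ccc(O)cc1)O2
F7 | step 3 | 4-[1-(4,4,5,5-tetramethyl-1,3,2-dioxaborolan-2-yl)ethenyl]phenol | C=C(B1OC(C)(C)C(C)(C)O1)c1ccc(O)cc1
F8 | step 3 | (2R,3R)-3,5-dihydroxy-2-(4-hydroxyphenyl)-6-[1-(4-hydroxyphenyl)ethenyl]-7-methoxychroman-4-one | COc1cc2c(c(O)c1C(=C)c1ccc(O)cc1)C(=O)[C@H](O)[C@@H](c1ccc(O)cc1)O2
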